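**Retrosynthetic overview**
1. Target ⇐ three closing operations (TBS off, CH2OH → CHO, TBDPS off); the (E,E)-diene is cut between C(Me)= and CH=, giving the ring A (E)-alkenyl iodide and a core carrying a MeC≡C– chain (hydrozirconation/Negishi coupling).
2. Core tertiary alcohol ⇐ methyl addition to a 6-oxabicyclo[3.2.1]octan-2-one, made in one key step by a Prins cyclisation terminated by a 1,2-shift (pinacol) that contracts an oxane to the oxolane; carbocycle and oxolane form together, after ring A.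
3. Cascade substrate (a 2,7-dioxabicyclo[2.2.1]heptane ketal) ⇐ Sharpless epoxide of an enynol + Roche-ester methyl ketone hydrazone + pent-3-ynyl Grignard (anti-carbomagnesiation fixes the E-alkene).
4. Ring A iodide ⇐ Robinson annulation, dehydrogenation, asymmetric methyl conjugate addition, Luche reduction, Still–Wittig 1,3-transposition, oxidation, Takai olefination.

Assumption: the target is taken exactly as drawn in the SMILES, and in step 3 the ligand enantiomer is the one that gives the (5S) ketone (the antipode is used if the sense of induction is opposite).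

**Route**

Step 1
Reactants: 1 2-methylpropanal; 2 pent-1-en-3-one
Product: 3 2,4,4-trimethylcyclohex-2-en-1-one
Conditions: H2SO4 (cat.), toluene, reflux, Dean–Stark
Reagents that add atoms: none
Why: Robinson annulation (acid-catalysed Michael addition of the aldehyde enol, then aldol condensation of the ethyl ketone onto the aldehyde) builds ring A with its gem-dimethyl carbon; no stereocentre.

Step 2
Reactants: 3 2,4,4-trimethylcyclohex-2-en-1-one
Product: 4 2,4,4-trimethylcyclohexa-2,5-dien-1-one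
Conditions: DDQ, dioxane, reflux
Reagents that add atoms: none
Why: DDQ dehydrogenation of the only CH2–CH2 unit next to the carbonyl gives the cross-conjugated dienone, which the quaternary carbon keeps from aromatising.

Step 3
Reactants: 4 2,4,4-trimethylcyclohexa-2,5-dien-1-one
Product: 5 (5S)-2,4,4,5-tetramethylcyclohex-2-en-1-one
Conditions: Cu(OTf)2 (2 mol %), (R,S,S)-binaphthol-derived bis(1-phenylethyl)amine phosphoramidite (4 mol %), Me2Zn, toluene, −25 °C
Reagents that add atoms: dimethylzinc C[Zn]C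
Why: copper-catalysed asymmetric conjugate addition goes to the unsubstituted enone (the 2-methyl enone is far less reactive) and the chiral copper–phosphoramidite complex sets the methyl-bearing centre (5S).

Step 4
Reactants: 5 (5S)-2,4,4,5-tetramethylcyclohex-2-en-1-one
Product: 6 (1R,5S)-2,4,4,5-tetramethylcyclohex-2-en-1-ol
Conditions: NaBH4, CeCl3·7H2O, MeOH, −78 °C
Reagents that add atoms: none
Why: Luche 1,2-reduction with axial hydride delivery on the half-chair (5-methyl equatorial) gives the pseudo-equatorial alcohol cis to that methyl group (1R).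

Step 5
Reactants: 6 (1R,5S)-2,4,4,5-tetramethylcyclohex-2-en-1-ol
Product: 7 trimethyl({[(1R,5S)-2,4,4,5-tetramethylcyclohex-2-en-1-yl]oxy}methyl)stannane
Conditions: KH, THF, 0 °C; then Me3SnCH2I, 0 °C → rt
Reagents that add atoms: iodomethyl(trimethyl)stannane C[Sn](C)(C)CI
Why: Williamson etherification of the potassium alkoxide; no stereocentre is touched.

Step 6
Reactants: 7 trimethyl({[(1R,5S)-2,4,4,5-tetramethylcyclohex-2-en-1-yl]oxy}methyl)stannane
Product: 8 [(1R,5S)-2,5,6,6-tetramethylcyclohex-2-en-1-yl]methanol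
Conditions: n-BuLi, THF, −78 → −20 °C
Reagents that add atoms: none
Why: Still–Wittig rearrangement: tin–lithium exchange and a suprafacial [2,3]-sigmatropic shift deliver CH2OH to the alkene terminus on the face of the former C–O bond, so the new centre (1R) is cis to the 5-methyl group and the alkene moves to the 2,3-position.

Step 7
Reactants: 8 [(1R,5S)-2,5,6,6-tetramethylcyclohex-2-en-1-yl]methanol
Product: 9 (1R,5S)-2,5,6,6-tetramethylcyclohex-2-ene-1-carbaldehyde
Conditions: DMP, NaHCO3, CH2Cl2, 0 °C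
Reagents that add atoms: none
Why: Dess–Martin oxidation under buffered non-basic conditions leaves the epimerisable, deconjugated α-centre intact.

Step 8
Reactants: 9 (1R,5S)-2,5,6,6-tetramethylcyclohex-2-ene-1-carbaldehyde
Product: 10 (E)-1-iodo-2-[(1R,5S)-2,5,6,6-tetramethylcyclohex-2-en-1-yl]ethene
Conditions: CrCl2, CHI3, THF, 0 °C
Reagents that add atoms: iodoform IC(I)I
Why: Takai iodo-olefination gives the E-alkenyl iodide under non-basic conditions, so the allylic centre is not epimerised.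

Step 9
Reactants: 11 methyl (2R)-3-hydroxy-2-methylpropanoate
Product: 12 methyl (2R)-3-[(tert-butyldimethylsilyl)oxy]-2-methylpropanoate
Conditions: TBSCl, imidazole, CH2Cl2, 0 °C → rt
Reagents that add atoms: tert-butyldimethylsilyl chloride CC(C)(C)[Si](C)(C)Cl
Why: standard silylation of the primary alcohol; the stereocentre (the later aldehyde α-carbon) comes from the chiral pool.

Step 10
Reactants: 12 methyl (2R)-3-[(tert-butyldimethylsilyl)oxy]-2-methylpropanoate
Product: 14 (3R)-4-[(tert-butyldimethylsilyl)oxy]-3-methylbutan-2-one, via Weinreb amide 13 (not isolated)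
Conditions: MeNHOMe·HCl, i-PrMgCl, THF, −20 °C; then MeMgBr, −20 → 0 °C
Reagents that add atoms: methylmagnesium bromide C[Mg]Br; N,O-dimethylhydroxylamine hydrochloride CNOC.Cl (its atoms stay only in 13)
Why: one-pot Weinreb ketone synthesis: the chelated tetrahedral adduct of the N-methoxy-N-methylamide with MeMgBr prevents over-addition and the α-centre is not enolised.

Step 11
Reactants: 14 (3R)-4-[(tert-butyldimethylsilyl)oxy]-3-methylbutan-2-one
Product: 15 1-[(3S)-4-[(tert-butyldimethylsilyl)oxy]-3-methylbutan-2-ylidene]-2,2-dimethylhydrazine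
Conditions: Me2NNH2, MgSO4, CH2Cl2, rt
Reagents that add atoms: 1,1-dimethylhydrazine CN(C)N
Why: hydrazone condensation under neutral dehydrating conditions (same spatial arrangement, descriptor changes by CIP only) prepares a clean methyl-side nucleophile for the epoxide opening.

Step 12
Reactants: 16 pent-3-yn-1-ol
Product: 17 5-bromopent-2-yne
Conditions: CBr4, PPh3, CH2Cl2, 0 °C
Reagents that add atoms: carbon tetrabromide BrC(Br)(Br)Br
Why: Appel bromination of the primary alcohol.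

Step 13
Reactants: 18 pent-4-yn-1-ol
Product: 19 tert-butyl(pent-4-yn-1-yloxy)diphenylsilane
Conditions: TBDPSCl, imidazole, CH2Cl2, rt
Reagents that add atoms: tert-butyldiphenylsilyl chloride CC(C)(C)[Si](Cl)(c1ccccc1)c1ccccc1
Why: silylation gives the acid-robust protecting group that is later kept while the TBS ether is removed.

Step 14
Reactants: 19 tert-butyl(pent-4-yn-1-yloxy)diphenylsilane; 20 2-bromoprop-2-en-1-ol
Product: 21 7-[(tert-butyldiphenylsilyl)oxy]-2-methylidenehept-3-yn-1-ol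
Conditions: Pd(PPh3)2Cl2 (3 mol %), CuI (6 mol %), Et3N, THF, rt
Reagents that add atoms: none
Why: Sonogashira coupling of the alkenyl bromide with the terminal alkyne gives the 2-alkynyl allylic alcohol.

Step 15
Reactants: 21 7-[(tert-butyldiphenylsilyl)oxy]-2-methylidenehept-3-yn-1-ol
Product: 22 [(2R)-2-{5-[(tert-butyldiphenylsilyl)oxy]pent-1-yn-1-yl}oxiran-2-yl]methanol
Conditions: Ti(OiPr)4 (10 mol %), D-(−)-diethyl tartrate (12 mol %), t-BuOOH, 4 Å MS, CH2Cl2, −20 °C
Reagents that add atoms: tert-butyl hydroperoxide CC(C)(C)OO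
Why: Sharpless asymmetric epoxidation of the 2-substituted allylic alcohol; the D-tartrate catalyst delivers oxygen to the face that gives the (R) quaternary centre, the single source of absolute configuration for the core.

Step 16
Reactants: 22 [(2R)-2-{5-[(tert-butyldiphenylsilyl)oxy]pent-1-yn-1-yl}oxiran-2-yl]methanol; 15 1-[(3S)-4-[(tert-butyldimethylsilyl)oxy]-3-methylbutan-2-ylidene]-2,2-dimethylhydrazine
Product: 23 (2R,6S)-7-[(tert-butyldimethylsilyl)oxy]-2-{5-[(tert-butyldiphenylsilyl)oxy]pent-1-yn-1-yl}-5-(2,2-dimethylhydrazinylidene)-6-methylheptane-1,2-diol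
Conditions: 15, LDA, THF, 0 °C; then 22 pre-treated with n-BuLi (1 equiv, −78 °C), −78 → 0 °C
Reagents that add atoms: none
Why: aza-enolate alkylation: deprotonation of 15 at its methyl group and attack on the CH2 terminus of the epoxide leave the C–O bond at the quaternary carbon untouched, giving the (R) tertiary propargylic alcohol (Payne rearrangement of this alkoxide is degenerate).

Step 17
Reactants: 23 (2R,6S)-7-[(tert-butyldimethylsilyl)oxy]-2-{5-[(tert-butyldiphenylsilyl)oxy]pent-1-yn-1-yl}-5-(2,2-dimethylhydrazinylidene)-6-methylheptane-1,2-diol; 17 5-bromopent-2-yne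
Product: 27 (1S,4R)-1-{(2R)-1-[(tert-butyldimethylsilyl)oxy]propan-2-yl}-4-[(1E)-5-[(tert-butyldiphenylsilyl)oxy]-1-(pent-3-yn-1-yl)pent-1-en-1-yl]-2,7-dioxabicyclo[2.2.1]heptane, via pent-3-ynylmagnesium bromide 24 (not isolated), via alkenyl hydrazone diol 25 (not isolated), via keto diol 26 (not isolated)
Conditions: 17, Mg, THF, rt; then 23, CuI (20 mol %), THF, 0 → 40 °C; then sat. aq. (CO2H)2, Et2O, rt; then CSA (5 mol %), 4 Å MS, CH2Cl2, rt
Reagents that add atoms: none
Why: copper-catalysed anti-carbomagnesiation of the propargylic magnesium alkoxide (alkyl to the proximal alkyne carbon, magnesium chelated on the distal one, proton on work-up) fixes the E-alkene with the pentynyl group cis to the silyloxypropyl chain; oxalic acid then hydrolyses the hydrazone and CSA closes the keto diol to the bicyclic ketal, whose ketal configuration is dictated by the (R) carbinol.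

Step 18
Reactants: 27 (1S,4R)-1-{(2R)-1-[(tert-butyldimethylsilyl)oxy]propan-2-yl}-4-[(1E)-5-[(tert-butyldiphenylsilyl)oxy]-1-(pent-3-yn-1-yl)pent-1-en-1-yl]-2,7-dioxabicyclo[2.2.1]heptane
Product: 28 (1S,5R,8S)-5-{(2R)-1-[(tert-butyldimethylsilyl)oxy]propan-2-yl}-8-{3-[(tert-butyldiphenylsilyl)oxy]propyl}-1-(pent-3-yn-1-yl)-6-oxabicyclo[3.2.1]octan-2-one
Conditions: TMSOTf (20 mol %), CH2Cl2, −78 → −40 °C; then Et3N
Reagents that add atoms: none
Why: Proposed new method: a ketal-initiated Prins–pinacol cascade in a bridged topology. Silylation of the tertiary ketal oxygen opens the strained ketal to the six-membered oxocarbenium ion. The E-alkene, on the flagpole of the boat, attacks the oxocarbenium carbon (future C5) through its CH end (future C8) while leaning over the CH2CH2 bridge, away from the ring oxygen, with H inside and the chain outside. In the resulting tertiary 2-oxabicyclo[2.2.2]octyl cation the CH2–O carbon (future C7), whose bond is parallel to the empty orbital and pushed by the ring oxygen, shifts from the silyloxy carbon (future C2) to the cationic carbon (future C1); this contracts the oxane to the oxolane, gives the ketone and releases TMSOTf. The (R) carbinol fixes C1 (S) and C5 (R), and the E-alkene with this approach fixes C8 (S). The closest known reaction type is the pinacol-terminated Prins cyclisation of allylic diol acetals to 3-acyl tetrahydrofurans and its bridged carbocyclic variants.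

Step 19
Reactants: 28 (1S,5R,8S)-5-{(2R)-1-[(tert-butyldimethylsilyl)oxy]propan-2-yl}-8-{3-[(tert-butyldiphenylsilyl)oxy]propyl}-1-(pent-3-yn-1-yl)-6-oxabicyclo[3.2.1]octan-2-one
Product: 29 (1S,2S,5R,8S)-5-{(2R)-1-[(tert-butyldimethylsilyl)oxy]propan-2-yl}-8-{3-[(tert-butyldiphenylsilyl)oxy]propyl}-2-methyl-1-(pent-3-yn-1-yl)-6-oxabicyclo[3.2.1]octan-2-ol
Conditions: MeLi, Et2O, −78 → −40 °C
Reagents that add atoms: methyllithium C[Li]
Why: 1,2-addition of the small organolithium from the face of the one-carbon bridge (axial attack; the other face is shielded by the axial C7H2 on C1) puts methyl axial and OH equatorial (2S).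

Step 20
Reactants: 29 (1S,2S,5R,8S)-5-{(2R)-1-[(tert-butyldimethylsilyl)oxy]propan-2-yl}-8-{3-[(tert-butyldiphenylsilyl)oxy]propyl}-2-methyl-1-(pent-3-yn-1-yl)-6-oxabicyclo[3.2.1]octan-2-ol; 10 (E)-1-iodo-2-[(1R,5S)-2,5,6,6-tetramethylcyclohex-2-en-1-yl]ethene
Product: 31 (1S,2S,5R,8S)-5-{(2R)-1-[(tert-butyldimethylsilyl)oxy]propan-2-yl}-8-{3-[(tert-butyldiphenylsilyl)oxy]propyl}-2-methyl-1-{(3E,5E)-4-methyl-6-[(1R,5S)-2,5,6,6-tetramethylcyclohex-2-en-1-yl]hexa-3,5-dien-1-yl}-6-oxabicyclo[3.2.1]octan-2-ol, via alkenylzirconocene 30 (not isolated)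
Conditions: Cp2Zr(H)Cl (3 equiv), THF, 40 °C; then 10, ZnCl2 (1.5 equiv), Pd(PPh3)4 (5 mol %), THF, rt
Reagents that add atoms: none
Why: syn-hydrozirconation (Zr at the methyl-bearing carbon after equilibration with excess reagent; one equivalent is held by the tertiary OH and returned on work-up) followed by zinc-assisted Negishi coupling with retention on both partners gives the E,E-diene.

Step 21
Reactants: 31 (as named in step 20)
Product: 32 (1S,2S,5R,8S)-8-{3-[(tert-butyldiphenylsilyl)oxy]propyl}-5-[(2R)-1-hydroxypropan-2-yl]-2-methyl-1-{(3E,5E)-4-methyl-6-[(1R,5S)-2,5,6,6-tetramethylcyclohex-2-en-1-yl]hexa-3,5-dien-1-yl}-6-oxabicyclo[3.2.1]octan-2-ol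
Conditions: CSA (10 mol %), MeOH/CH2Cl2 1:1, 0 °C
Reagents that add atoms: none
Why: selective acid-catalysed methanolysis removes the primary TBS ether while the TBDPS ether (about two orders of magnitude more acid-stable), the diene and the tertiary alcohol survive.

Step 22
Reactants: 32 (as named in step 21)
Product: 33 (2S)-2-[(1S,2S,5R,8S)-8-{3-[(tert-butyldiphenylsilyl)oxy]propyl}-2-hydroxy-2-methyl-1-{(3E,5E)-4-methyl-6-[(1R,5S)-2,5,6,6-tetramethylcyclohex-2-en-1-yl]hexa-3,5-dien-1-yl}-6-oxabicyclo[3.2.1]octan-5-yl]propanal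
Conditions: DMP, NaHCO3, CH2Cl2, 0 °C → rt
Reagents that add atoms: none
Why: Dess–Martin oxidation of the only primary alcohol under buffered conditions avoids epimerisation of the α-centre and retro-oxa-Michael opening of the ether.

Step 23
Reactants: 33 (as named in step 22)
Product: 34 (2S)-2-[(1S,2S,5R,8S)-2-hydroxy-8-(3-hydroxypropyl)-2-methyl-1-{(3E,5E)-4-methyl-6-[(1R,5S)-2,5,6,6-tetramethylcyclohex-2-en-1-yl]hexa-3,5-dien-1-yl}-6-oxabicyclo[3.2.1]octan-5-yl]propanal (target)
Conditions: HF·pyridine, pyridine, THF, 0 °C → rt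
Reagents that add atoms: none
Why: buffered fluoride desilylation removes the TBDPS ether under mildly acidic conditions that the β-alkoxy aldehyde tolerates.

**Compound list**
1 | 2-methylpropanal | CC(C)C=O | starting material
2 | pent-1-en-3-one | CCC(=O)C=C | starting material
3 | 2,4,4-trimethylcyclohex-2-en-1-one | CC1=CC(C)(C)CCC1=O | intermediate
4 | 2,4,4-trimethylcyclohexa-2,5-dien-1-one | CC1=CC(C)(C)C=CC1=O | intermediate
5 | (5S)-2,4,4,5-tetramethylcyclohex-2-en-1-one | CC1=CC(C)(C)[C@@H](C)CC1=O | intermediate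
6 | (1R,5S)-2,4,4,5-tetramethylcyclohex-2-en-1-ol | CC1=CC(C)(C)[C@@H](C)C[C@H]1O | intermediate
7 | trimethyl({[(1R,5S)-2,4,4,5-tetramethylcyclohex-2-en-1-yl]oxy}methyl)stannane | CC1=CC(C)(C)[C@@H](C)C[C@H]1OC[Sn](C)(C)C | intermediate
8 | [(1R,5S)-2,5,6,6-tetramethylcyclohex-2-en-1-yl]methanol | CC1=CC[C@H](C)C(C)(C)[C@@H]1CO | intermediate
9 | (1R,5S)-2,5,6,6-tetramethylcyclohex-2-ene-1-carbaldehyde | CC1=CC[C@H](C)C(C)(C)[C@@H]1C=O | intermediate
10 | (E)-1-iodo-2-[(1R,5S)-2,5,6,6-tetramethylcyclohex-2-en-1-yl]ethene | CC1=CC[C@H](C)C(C)(C)[C@@H]1/C=C/I | intermediate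
11 | methyl (2R)-3-hydroxy-2-methylpropanoate | COC(=O)[C@H](C)CO | starting material
12 | methyl (2R)-3-[(tert-butyldimethylsilyl)oxy]-2-methylpropanoate | COC(=O)[C@H](C)CO[Si](C)(C)C(C)(C)C | intermediate
13 | (2R)-3-[(tert-butyldimethylsilyl)oxy]-N-methoxy-N,2-dimethylpropanamide | CON(C)C(=O)[C@H](C)CO[Si](C)(C)C(C)(C)C | intermediate
14 | (3R)-4-[(tert-butyldimethylsilyl)oxy]-3-methylbutan-2-one | CC(=O)[C@H](C)CO[Si](C)(C)C(C)(C)C | intermediate
15 | 1-[(3S)-4-[(tert-butyldimethylsilyl)oxy]-3-methylbutan-2-ylidene]-2,2-dimethylhydrazine | CN(C)N=C(C)[C@H](C)CO[Si](C)(C)C(C)(C)C | intermediate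
16 | pent-3-yn-1-ol | CC#CCCO | starting material
17 | 5-bromopent-2-yne | CC#CCCBr | intermediate
18 | pent-4-yn-1-ol | C#CCCCO | starting material
19 | tert-butyl(pent-4-yn-1-yloxy)diphenylsilane | C#CCCCO[Si](c1ccccc1)(c1ccccc1)C(C)(C)C | intermediate
20 | 2-bromoprop-2-en-1-ol | C=C(Br)CO | starting material
21 | 7-[(tert-butyldiphenylsilyl)oxy]-2-methylidenehept-3-yn-1-ol | C=C(CO)C#CCCCO[Si](c1ccccc1)(c1ccccc1)C(C)(C)C | intermediate
22 | [(2R)-2-{5-[(tert-butyldiphenylsilyl)oxy]pent-1-yn-1-yl}oxiran-2-yl]methanol | OC[C@]1(C#CCCCO[Si](c2ccccc2)(c2ccccc2)C(C)(C)C)CO1 | intermediate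
23 | (2R,6S)-7-[(tert-butyldimethylsilyl)oxy]-2-{5-[(tert-butyldiphenylsilyl)oxy]pent-1-yn-1-yl}-5-(2,2-dimethylhydrazinylidene)-6-methylheptane-1,2-diol | CN(C)N=C(CC[C@](O)(CO)C#CCCCO[Si](c1ccccc1)(c1ccccc1)C(C)(C)C)[C@H](C)CO[Si](C)(C)C(C)(C)C | intermediate
24 | pent-3-yn-1-ylmagnesium bromide | CC#CCC[Mg]Br | intermediate
25 | (2R,6S)-7-[(tert-butyldimethylsilyl)oxy]-2-[(1E)-5-[(tert-butyldiphenylsilyl)oxy]-1-(pent-3-yn-1-yl)pent-1-en-1-yl]-5-(2,2-dimethylhydrazinylidene)-6-methylheptane-1,2-diol | CN(C)N=C(CC[C@](O)(CO)/C(CCC#CC)=C/CCCO[Si](c1ccccc1)(c1ccccc1)C(C)(C)C)[C@H](C)CO[Si](C)(C)C(C)(C)C | intermediate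
26 | (2R,6R)-1-[(tert-butyldimethylsilyl)oxy]-6-[(1E)-5-[(tert-butyldiphenylsilyl)oxy]-1-(pent-3-yn-1-yl)pent-1-en-1-yl]-6,7-dihydroxy-2-methylheptan-3-one | O=C(CC[C@](O)(CO)/C(CCC#CC)=C/CCCO[Si](c1ccccc1)(c1ccccc1)C(C)(C)C)[C@H](C)CO[Si](C)(C)C(C)(C)C | intermediate
27 | (1S,4R)-1-{(2R)-1-[(tert-butyldimethylsilyl)oxy]propan-2-yl}-4-[(1E)-5-[(tert-butyldiphenylsilyl)oxy]-1-(pent-3-yn-1-yl)pent-1-en-1-yl]-2,7-dioxabicyclo[2.2.1]heptane | CC#CCC/C(=C\CCCO[Si](c1ccccc1)(c1ccccc1)C(C)(C)C)[C@@]12CO[C@@](CC1)(O2)[C@H](C)CO[Si](C)(C)C(C)(C)C | intermediate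
28 | (1S,5R,8S)-5-{(2R)-1-[(tert-butyldimethylsilyl)oxy]propan-2-yl}-8-{3-[(tert-butyldiphenylsilyl)oxy]propyl}-1-(pent-3-yn-1-yl)-6-oxabicyclo[3.2.1]octan-2-one | CC#CCC[C@]12CO[C@]([C@H](C)CO[Si](C)(C)C(C)(C)C)(CCC1=O)[C@H]2CCCO[Si](c1ccccc1)(c1ccccc1)C(C)(C)C | intermediate
29 | (1S,2S,5R,8S)-5-{(2R)-1-[(tert-butyldimethylsilyl)oxy]propan-2-yl}-8-{3-[(tert-butyldiphenylsilyl)oxy]propyl}-2-methyl-1-(pent-3-yn-1-yl)-6-oxabicyclo[3.2.1]octan-2-ol | CC#CCC[C@]12CO[C@]([C@H](C)CO[Si](C)(C)C(C)(C)C)(CC[C@]1(C)O)[C@H]2CCCO[Si](c1ccccc1)(c1ccccc1)C(C)(C)C | intermediate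
30 | (E)-alkenylzirconocene chloride of 29 (Zr on the methyl-bearing alkene carbon, trans to the chain; tertiary OH as its zirconocene alkoxide) | C/C(=C\CC[C@]12CO[C@]([C@H](C)CO[Si](C)(C)C(C)(C)C)(CC[C@]1(C)O[Zr](Cl)(C3C=CC=C3)C3C=CC=C3)[C@H]2CCCO[Si](c3ccccc3)(c3ccccc3)C(C)(C)C)[Zr](Cl)(C3C=CC=C3)C3C=CC=C3 | intermediate
31 | (1S,2S,5R,8S)-5-{(2R)-1-[(tert-butyldimethylsilyl)oxy]propan-2-yl}-8-{3-[(tert-butyldiphenylsilyl)oxy]propyl}-2-methyl-1-{(3E,5E)-4-methyl-6-[(1R,5S)-2,5,6,6-tetramethylcyclohex-2-en-1-yl]hexa-3,5-dien-1-yl}-6-oxabicyclo[3.2.1]octan-2-ol | CC1=CC[C@H](C)C(C)(C)[C@@H]1/C=C/C(C)=C/CC[C@]12CO[C@]([C@H](C)CO[Si](C)(C)C(C)(C)C)(CC[C@]1(C)O)[C@H]2CCCO[Si](c1ccccc1)(c1ccccc1)C(C)(C)C | intermediate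
32 | (1S,2S,5R,8S)-8-{3-[(tert-butyldiphenylsilyl)oxy]propyl}-5-[(2R)-1-hydroxypropan-2-yl]-2-methyl-1-{(3E,5E)-4-methyl-6-[(1R,5S)-2,5,6,6-tetramethylcyclohex-2-en-1-yl]hexa-3,5-dien-1-yl}-6-oxabicyclo[3.2.1]octan-2-ol | CC1=CC[C@H](C)C(C)(C)[C@@H]1/C=C/C(C)=C/CC[C@]12CO[C@]([C@H](C)CO)(CC[C@]1(C)O)[C@H]2CCCO[Si](c1ccccc1)(c1ccccc1)C(C)(C)C | intermediate
33 | (2S)-2-[(1S,2S,5R,8S)-8-{3-[(tert-butyldiphenylsilyl)oxy]propyl}-2-hydroxy-2-methyl-1-{(3E,5E)-4-methyl-6-[(1R,5S)-2,5,6,6-tetramethylcyclohex-2-en-1-yl]hexa-3,5-dien-1-yl}-6-oxabicyclo[3.2.1]octan-5-yl]propanal | CC1=CC[C@H](C)C(C)(C)[C@@H]1/C=C/C(C)=C/CC[C@]12CO[C@]([C@H](C)C=O)(CC[C@]1(C)O)[C@H]2CCCO[Si](c1ccccc1)(c1ccccc1)C(C)(C)C | intermediate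
34 | (2S)-2-[(1S,2S,5R,8S)-2-hydroxy-8-(3-hydroxypropyl)-2-methyl-1-{(3E,5E)-4-methyl-6-[(1R,5S)-2,5,6,6-tetramethylcyclohex-2-en-1-yl]hexa-3,5-dien-1-yl}-6-oxabicyclo[3.2.1]octan-5-yl]propanal | CC1=CC[C@H](C)C(C)(C)[C@@H]1/C=C/C(C)=C/CC[C@]12CO[C@]([C@H](C)C=O)(CC[C@]1(C)O)[C@H]2CCCO | target

**Totals and risks**

Total step count: 23. Longest linear sequence: 12 steps (steps 1–8, then 20–23).

Three steps most likely to fail:

1. Step 18 (the proposed new cascade). Risks are migration of the CH2CH2 bridge carbon instead of the CH2O carbon, the wrong face at C8, and loss of a proton instead of the shift. The fallback uses two known reaction types, run separately, and sets out from 27. TiCl4 (CH2Cl2, −90 °C) effects a chloride-terminated Prins cyclisation to the chloro alcohol 5-chloro-2-oxabicyclo[2.2.2]octan-4-ol F1 (fully substituted as in the block below), chloride entering on the C7–C8 bridge side, anti to the C6 side chain. F1 is purified and rearranged with AgBF4 (2,6-di-tert-butylpyridine, CH2Cl2, −78 °C) in a halophile-triggered semipinacol shift; only the bridgehead–CH2O bond is antiperiplanar to the departing chloride, so that carbon migrates. The fallback comes back to the route at 28. It shares the cationic manifold of the cascade, so it is the weakest of the three fallbacks.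

2. Step 19 (facial selectivity of methyl addition). If methyllithium adds from the oxa-bridge face, the complementary known sequence is used, setting out from 28. Wittig methylenation (Ph3PCH3Br, KOt-Bu, toluene, 80 °C) gives the 2-methylidene compound F2. mCPBA (NaHCO3, CH2Cl2, 0 °C) then places oxygen on that same face, giving the spiro-epoxide F3. LiEt3BH (THF, 0 °C) opens F3 at CH2, which turns the epoxide carbon into the methyl group and the oxygen into the equatorial OH. The fallback comes back at 29.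

3. Step 20 (regiochemistry of hydrozirconation and the one-pot coupling). The fallback sets out from 29 and from 9. Hydrozirconation of 29 followed by I2 (THF, 0 °C) gives the (E)-alkenyl iodide F4, which can be freed from its regioisomer by chromatography. Aldehyde 9 with CrCl2, LiI and Cl2CHBpin (THF, rt) gives the (E)-alkenyl pinacol boronate F5. Suzuki–Miyaura coupling of F4 and F5 (Pd(dppf)Cl2, aq. K3PO4, THF, rt) comes back at 31.

Further compounds
F1 | step 18 | 5-chloro-5-(pent-3-yn-1-yl)-6-{3-[(tert-butyldiphenylsilyl)oxy]propyl}-1-{(2R)-1-[(tert-butyldimethylsilyl)oxy]propan-2-yl}-2-oxabicyclo[2.2.2]octan-4-ol (C6 chain on the O2–C3 side, Cl on the C7–C8 side) | CC#CCC[C@@]1(Cl)[C@@]2(O)CO[C@@](CC2)([C@H](C)CO[Si](C)(C)C(C)(C)C)[C@H]1CCCO[Si](c3ccccc3)(c3ccccc3)C(C)(C)C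
F2 | step 19 | 2-methylidene analogue of 28 (exocyclic C2=CH2 in place of C2=O) | CC#CCC[C@]12CO[C@]([C@H](C)CO[Si](C)(C)C(C)(C)C)(CCC1=C)[C@H]2CCCO[Si](c1ccccc1)(c1ccccc1)C(C)(C)C
F3 | step 19 | spiro-epoxide of F2 at C2 (epoxide oxygen on the oxa-bridge face, CH2 on the face of the one-carbon bridge) | CC#CCC[C@]12CO[C@]([C@H](C)CO[Si](C)(C)C(C)(C)C)(CC[C@@]13CO3)[C@H]2CCCO[Si](c1ccccc1)(c1ccccc1)C(C)(C)C
F4 | step 20 | analogue of 29 with a (3E)-4-iodopent-3-en-1-yl chain on C1 in place of pent-3-yn-1-yl | C/C(I)=C\CC[C@]12CO[C@]([C@H](C)CO[Si](C)(C)C(C)(C)C)(CC[C@]1(C)O)[C@H]2CCCO[Si](c1ccccc1)(c1ccccc1)C(C)(C)C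
F5 | step 20 | 4,4,5,5-tetramethyl-2-{(E)-2-[(1R,5S)-2,5,6,6-tetramethylcyclohex-2-en-1-yl]ethenyl}-1,3,2-dioxaborolane | CC1=CC[C@H](C)C(C)(C)[C@@H]1/C=C/B1OC(C)(C)C(C)(C)O1
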